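**Assumption:** the SMILES is taken at face value, i.e. (3R) at the lactone carbon and (S) at the side-chain carbinol; equivalents and temperatures are indicative. The route is a paper plan and has not been run.

## Retrosynthetic overview

1. Target 21 ⇐ 20 (aryl methyl ether cleavage) ⇐ 19 (C–S hydrogenolysis turns the dithiane carbon into the C2' methylene) ⇐ 17 (lactone C–O bond from a hydroxy amide).
2. Key disconnection of 17 at C1'–C2' and C2'–C3': the carbanion of 2-silyl-1,3-dithiane 10 (a masked carbonyl carbon used as a nucleophile) joins the terminal CH2 of epoxide 9 and the CH2 of (S)-propylene oxide 11. A 1,4-Brook silyl shift relays the anion, and succinic anhydride 12 caps the last alkoxide, all in one flask.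
3. Epoxide 9 ⇐ ortho-metalated amide 4 + (S)-epichlorohydrin 5; 4 ⇐ acid 1 + diethylamine 2.
4. Rings: the benzene ring is bought; the dithiane ring is bought and destroyed in step 5; the δ-lactone is the only ring built, closed in step 4 after the key coupling.
5. Both stereocenters come from the two chiral-pool epoxides and are never reaction sites.

## Route

**Step 1**
Reactants: 1 2,5-dimethoxybenzoic acid; 2 diethylamine
Product: 4 N,N-diethyl-2,5-dimethoxybenzamide, via acid chloride 3 (not isolated)
Conditions: SOCl2, cat. DMF, toluene, 70 °C; evaporate; then 2, 2 M NaOH(aq), CH2Cl2, 0 °C → rt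
Reagents that add atoms: thionyl chloride, O=S(Cl)Cl (its chlorine is held only by intermediate 3)
Why: Acyl chloride formation followed by Schotten–Baumann amidation is a routine nucleophilic acyl substitution that installs a tertiary amide serving both as a strong ortho-directing group and as a carboxyl mask inert to organolithiums, and no stereocenter is involved.

**Step 2**
Reactants: 4 N,N-diethyl-2,5-dimethoxybenzamide; 5 (S)-epichlorohydrin
Product: 9 N,N-diethyl-3,6-dimethoxy-2-[(2S)-oxiran-2-ylmethyl]benzamide, via aryllithium 6 (not isolated), via arylmagnesium bromide 7 (not isolated), via chlorohydrin 8 (not isolated)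
Conditions: s-BuLi, TMEDA, THF, −78 °C, 1 h; MgBr2·OEt2, −78 → −40 °C; CuI (10 mol %), 5 (1.5 equiv), −40 → 0 °C; then 2 M NaOH(aq), MeOH, rt
Reagents that add atoms: sec-butyllithium, [Li]C(C)CC (lithium of 6 only); MgBr2·OEt2, Br[Mg]Br (MgBr of 7 only)
Why: Directed ortho-metalation takes place at C6, the only position flanked by both the amide and a methoxy group, and after lithium-to-magnesium exchange the aryl Grignard opens the epoxide of 5 at its unsubstituted ring carbon under CuI catalysis, so that base-induced closure of the chlorohydrin (intramolecular Williamson etherification) gives a new terminal epoxide whose stereocenter is carried over untouched from the chiral pool ((S) in, (S) out).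

**Step 3 (key step)**
Reactants: 9 N,N-diethyl-3,6-dimethoxy-2-[(2S)-oxiran-2-ylmethyl]benzamide; 10 2-(tert-butyldimethylsilyl)-1,3-dithiane; 11 (S)-propylene oxide; 12 succinic anhydride
Product: 17 4-{[(2S)-1-{2-[(2S)-2-[(tert-butyldimethylsilyl)oxy]-3-[2-(diethylcarbamoyl)-3,6-dimethoxyphenyl]propyl]-1,3-dithian-2-yl}propan-2-yl]oxy}-4-oxobutanoic acid, via lithiated silyl dithiane 13 (not isolated), via first lithium alkoxide 14 (not isolated), via Brook-shifted lithiodithiane 15 (not isolated), via second lithium alkoxide 16 (not isolated)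
Conditions: 10 (1.05 equiv), t-BuLi, Et2O, −78 → −45 °C; 9 (1.0 equiv), Et2O, −78 → −25 °C; 11 (1.5 equiv), THF/HMPA (10:1), −78 → 0 °C; 12 (3 equiv), THF, 0 °C → rt; cold 1 M HCl work-up
Reagents that add atoms: tert-butyllithium, [Li]C(C)(C)C (lithium of 13 to 16 only)
Why: In this silyl-dithiane linchpin coupling (anion relay with a solvent-controlled 1,4-Brook rearrangement) the lithiated dithiane, an acyl anion equivalent, opens 9 at its terminal carbon in Et2O, HMPA then moves the silyl group onto the new alkoxide and regenerates a dithiane carbanion that opens 11 at its CH2 group, and the resulting secondary lithium alkoxide is acylated in the same flask by succinic anhydride, so the umpoled carbon joins two electrophilic epoxide carbons while both stereocenters are brought in unchanged by the two enantiopure epoxides and the two oxygens come out differentiated.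

**Step 4**
Reactants: 17 4-{[(2S)-1-{2-[(2S)-2-[(tert-butyldimethylsilyl)oxy]-3-[2-(diethylcarbamoyl)-3,6-dimethoxyphenyl]propyl]-1,3-dithian-2-yl}propan-2-yl]oxy}-4-oxobutanoic acid
Product: 19 4-{[(2S)-1-(2-{[(3S)-5,8-dimethoxy-1-oxo-3,4-dihydro-1H-isochromen-3-yl]methyl}-1,3-dithian-2-yl)propan-2-yl]oxy}-4-oxobutanoic acid, via hydroxy amide 18 (not isolated)
Conditions: TsOH·H2O (2.5 equiv), toluene, 90 °C
Reagents that add atoms: none
Why: The Brønsted acid cleaves the secondary silyl ether and the freed hydroxyl attacks the neighbouring protonated N,N-diethylbenzamide in a six-membered acyl substitution (acid-mediated lactonization of a hydroxy amide) that expels diethylamine, and because the C–O bond at the stereocenter is never broken its configuration is retained.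

**Step 5**
Reactants: 19 4-{[(2S)-1-(2-{[(3S)-5,8-dimethoxy-1-oxo-3,4-dihydro-1H-isochromen-3-yl]methyl}-1,3-dithian-2-yl)propan-2-yl]oxy}-4-oxobutanoic acid
Product: 20 4-({(2S)-5-[(3R)-5,8-dimethoxy-1-oxo-3,4-dihydro-1H-isochromen-3-yl]pentan-2-yl}oxy)-4-oxobutanoic acid
Conditions: Raney Ni (W-2, washed neutral), EtOH/THF, 60 °C
Reagents that add atoms: none
Why: Raney nickel hydrogenolysis of both C–S bonds (Mozingo desulfurization) turns the dithioketal carbon into the C2' methylene without touching the lactone, ester, acid or aryl ethers, and no stereocenter is at a reacting bond (the lactone descriptor changes from S to R only because sulfur leaves the priority count).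

**Step 6**
Reactants: 20 4-({(2S)-5-[(3R)-5,8-dimethoxy-1-oxo-3,4-dihydro-1H-isochromen-3-yl]pentan-2-yl}oxy)-4-oxobutanoic acid
Product: 21 Aspergimarin B, 4-({(2S)-5-[(3R)-5,8-dihydroxy-1-oxo-3,4-dihydro-1H-isochromen-3-yl]pentan-2-yl}oxy)-4-oxobutanoic acid
Conditions: BBr3 (8 equiv), CH2Cl2, −78 → 0 °C; ice-water quench under N2
Reagents that add atoms: none
Why: BBr3 cleaves both aryl methyl ethers by Lewis acid complexation followed by bromide SN2 attack on the methyl groups, a pathway that is much slower at the secondary carbons of the lactone and succinate C–O bonds at low temperature, so both esters and both stereocenters are expected to survive.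

## Compound list

1 | 2,5-dimethoxybenzoic acid | COc1ccc(OC)c(C(=O)O)c1 | starting material
2 | diethylamine | CCNCC | starting material
3 | 2,5-dimethoxybenzoyl chloride | COc1ccc(OC)c(C(=O)Cl)c1 | intermediate (not isolated)
4 | N,N-diethyl-2,5-dimethoxybenzamide | CCN(CC)C(=O)c1cc(OC)ccc1OC | intermediate
5 | (S)-epichlorohydrin, (2S)-2-(chloromethyl)oxirane | ClC[C@@H]1CO1 | starting material
6 | N,N-diethyl-2-lithio-3,6-dimethoxybenzamide | CCN(CC)C(=O)c1c([Li])c(OC)ccc1OC | intermediate (not isolated)
7 | [2-(diethylcarbamoyl)-3,6-dimethoxyphenyl]magnesium bromide | CCN(CC)C(=O)c1c([Mg]Br)c(OC)ccc1OC | intermediate (not isolated)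
8 | N,N-diethyl-2-[(2S)-3-chloro-2-hydroxypropyl]-3,6-dimethoxybenzamide | CCN(CC)C(=O)c1c(C[C@H](O)CCl)c(OC)ccc1OC | intermediate (not isolated)
9 | N,N-diethyl-3,6-dimethoxy-2-[(2S)-oxiran-2-ylmethyl]benzamide | CCN(CC)C(=O)c1c(C[C@H]2CO2)c(OC)ccc1OC | intermediate
10 | 2-(tert-butyldimethylsilyl)-1,3-dithiane | CC(C)(C)[Si](C)(C)C1SCCCS1 | starting material
11 | (S)-propylene oxide, (2S)-2-methyloxirane | C[C@H]1CO1 | starting material
12 | succinic anhydride | O=C1CCC(=O)O1 | starting material
13 | 2-lithio-2-(tert-butyldimethylsilyl)-1,3-dithiane | CC(C)(C)[Si](C)(C)C1([Li])SCCCS1 | intermediate (not isolated)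
14 | lithium (2S)-1-[2-(tert-butyldimethylsilyl)-1,3-dithian-2-yl]-3-[2-(diethylcarbamoyl)-3,6-dimethoxyphenyl]propan-2-olate | CCN(CC)C(=O)c1c(C[C@H](O[Li])CC2([Si](C)(C)C(C)(C)C)SCCCS2)c(OC)ccc1OC | intermediate (not isolated)
15 | 2-{(2S)-2-[(tert-butyldimethylsilyl)oxy]-3-(2-lithio-1,3-dithian-2-yl)propyl}-N,N-diethyl-3,6-dimethoxybenzamide | CCN(CC)C(=O)c1c(C[C@H](O[Si](C)(C)C(C)(C)C)CC2([Li])SCCCS2)c(OC)ccc1OC | intermediate (not isolated)
16 | lithium (2S)-1-{2-[(2S)-2-[(tert-butyldimethylsilyl)oxy]-3-[2-(diethylcarbamoyl)-3,6-dimethoxyphenyl]propyl]-1,3-dithian-2-yl}propan-2-olate | CCN(CC)C(=O)c1c(C[C@H](O[Si](C)(C)C(C)(C)C)CC2(C[C@H](C)O[Li])SCCCS2)c(OC)ccc1OC | intermediate (not isolated)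
17 | 4-{[(2S)-1-{2-[(2S)-2-[(tert-butyldimethylsilyl)oxy]-3-[2-(diethylcarbamoyl)-3,6-dimethoxyphenyl]propyl]-1,3-dithian-2-yl}propan-2-yl]oxy}-4-oxobutanoic acid | CCN(CC)C(=O)c1c(C[C@H](O[Si](C)(C)C(C)(C)C)CC2(C[C@H](C)OC(=O)CCC(=O)O)SCCCS2)c(OC)ccc1OC | intermediate
18 | 4-{[(2S)-1-{2-[(2S)-3-[2-(diethylcarbamoyl)-3,6-dimethoxyphenyl]-2-hydroxypropyl]-1,3-dithian-2-yl}propan-2-yl]oxy}-4-oxobutanoic acid | CCN(CC)C(=O)c1c(C[C@H](O)CC2(C[C@H](C)OC(=O)CCC(=O)O)SCCCS2)c(OC)ccc1OC | intermediate (not isolated)
19 | 4-{[(2S)-1-(2-{[(3S)-5,8-dimethoxy-1-oxo-3,4-dihydro-1H-isochromen-3-yl]methyl}-1,3-dithian-2-yl)propan-2-yl]oxy}-4-oxobutanoic acid | COc1ccc(OC)c2C(=O)O[C@H](CC3(C[C@H](C)OC(=O)CCC(=O)O)SCCCS3)Cc12 | intermediate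
20 | 4-({(2S)-5-[(3R)-5,8-dimethoxy-1-oxo-3,4-dihydro-1H-isochromen-3-yl]pentan-2-yl}oxy)-4-oxobutanoic acid | COc1ccc(OC)c2C(=O)O[C@H](CCC[C@H](C)OC(=O)CCC(=O)O)Cc12 | intermediate
21 | Aspergimarin B | C[C@@H](CCC[C@@H]1Cc2c(O)ccc(O)c2C(=O)O1)OC(=O)CCC(=O)O | target

The carbinol carbon that becomes the lactone C3 keeps one spatial arrangement from 5 to 21. Its descriptor reads S while the dithiane is present (8, 9, 14 to 19) and R once the sulfur is gone (20, 21).

## Summary

Total step count: 6. Longest linear sequence: 6 steps (1 → 4 → 9 → 17 → 19 → 20 → 21); compounds 2, 5, 10, 11 and 12 are bought.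

## The three steps most likely to fail

**Step 3.** The risks are a premature silyl shift promoted by the amide oxygen (which would let anion 15 meet unreacted 9), benzylic deprotonation of 9 or within 15, and attack of alkoxide 14 on the amide. The fallback drops the silyl relay for a stepwise double alkylation and sets out from 9. 1,3-Dithiane is deprotonated with n-BuLi (THF, −30 °C) to 2-lithio-1,3-dithiane F1, which opens 9 at the terminal carbon to give N,N-diethyl-2-[(2S)-3-(1,3-dithian-2-yl)-2-hydroxypropyl]-3,6-dimethoxybenzamide F2. Silylation with TBSCl and imidazole in DMF gives 2-{(2S)-2-[(tert-butyldimethylsilyl)oxy]-3-(1,3-dithian-2-yl)propyl}-N,N-diethyl-3,6-dimethoxybenzamide F3. Deprotonation of F3 with t-BuLi in THF/HMPA at −78 °C gives the lithiodithiane 15, where the fallback comes back to the route; 11 and then 12 are added as in step 3 to reach 17.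

**Step 2.** The risks are a sluggish copper-catalysed opening of 5 by the doubly ortho-substituted aryl Grignard, and over-addition to the product epoxide. The fallback builds the epoxide from an alkene and sets out from 4. The Grignard 7, made as in step 2, is allylated with allyl bromide (CuI cat., −40 → 0 °C) to N,N-diethyl-3,6-dimethoxy-2-(prop-2-en-1-yl)benzamide F4. Epoxidation with mCPBA (CH2Cl2, NaHCO3, 0 °C) gives racemic N,N-diethyl-3,6-dimethoxy-2-(oxiran-2-ylmethyl)benzamide F5. Hydrolytic kinetic resolution follows, with (S,S)-(salen)Co(OAc) (0.5 mol %; salen = N,N'-bis(3,5-di-tert-butylsalicylidene)-1,2-cyclohexanediaminate, trivalent cobalt) and H2O (0.55 equiv). By analogy with simple alkyl-substituted terminal epoxides this should hydrolyse the (R)-epoxide to N,N-diethyl-2-[(2R)-2,3-dihydroxypropyl]-3,6-dimethoxybenzamide F6 and leave the (S)-epoxide 9, where the fallback comes back to the route. The catalyst sense is from memory and should be confirmed on a small scale by chiral HPLC against 9 made from 5.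

**Step 6.** The risks are BBr3 attacking the succinate or lactone C–O bonds and slow cleavage of the non-chelated 5-methoxy group. The fallback replaces Lewis acid cleavage by an oxidation–reduction pair and sets out from 20. Oxidative demethylation with (NH4)2Ce(NO3)6 in MeCN/H2O at 0 °C gives the quinone 4-({(2S)-5-[(3R)-1,5,8-trioxo-3,4,5,8-tetrahydro-1H-isochromen-3-yl]pentan-2-yl}oxy)-4-oxobutanoic acid F7. F7 is reduced at once with Na2S2O4 in EtOAc/H2O to the hydroquinone 21, where the fallback comes back to the route.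

## Further compounds

F1 | step 3 | 2-lithio-1,3-dithiane | [Li]C1SCCCS1
F2 | step 3 | N,N-diethyl-2-[(2S)-3-(1,3-dithian-2-yl)-2-hydroxypropyl]-3,6-dimethoxybenzamide | CCN(CC)C(=O)c1c(C[C@H](O)CC2SCCCS2)c(OC)ccc1OC
F3 | step 3 | 2-{(2S)-2-[(tert-butyldimethylsilyl)oxy]-3-(1,3-dithian-2-yl)propyl}-N,N-diethyl-3,6-dimethoxybenzamide | CCN(CC)C(=O)c1c(C[C@H](O[Si](C)(C)C(C)(C)C)CC2SCCCS2)c(OC)ccc1OC
F4 | step 2 | N,N-diethyl-3,6-dimethoxy-2-(prop-2-en-1-yl)benzamide | CCN(CC)C(=O)c1c(CC=C)c(OC)ccc1OC
F5 | step 2 | racemic N,N-diethyl-3,6-dimethoxy-2-(oxiran-2-ylmethyl)benzamide | CCN(CC)C(=O)c1c(CC2CO2)c(OC)ccc1OC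
F6 | step 2 | N,N-diethyl-2-[(2R)-2,3-dihydroxypropyl]-3,6-dimethoxybenzamide | CCN(CC)C(=O)c1c(C[C@@H](O)CO)c(OC)ccc1OC
F7 | step 6 | 4-({(2S)-5-[(3R)-1,5,8-trioxo-3,4,5,8-tetrahydro-1H-isochromen-3-yl]pentan-2-yl}oxy)-4-oxobutanoic acid | C[C@@H](CCC[C@@H]1CC2=C(C(=O)O1)C(=O)C=CC2=O)OC(=O)CCC(=O)O
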